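**Retrosynthetic overview**

1. The target (germacranolide numbering: C1/C10 epoxide with C14 methyl, C3 carbinol, C4 bearing C15H2OH, C4=C5, C6–O/C12 lactone with C11=C13, C8 ester) is traced back, through PMB removal, epoxidation of C1=C10, methacrylation of O8 and oxidative lactonisation (O6/C12), to a protected (1(10)E,4Z)-cyclodeca-1(10),4-diene.
2. Enabling feature: the epoxide (a masked E-alkene, C1–C10) and the C4=C5 alkene are 1,5-related through C2–C3, so the ten-membered ring is a cyclodeca-1,5-diene, the retron of a Cope rearrangement of a 1,2-dialkenylcyclohexane (ring C5–C10).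
3. The ten-membered ring is therefore made from a cyclohexanol by an anionic oxy-Cope ring expansion that forms C2–C3 and breaks C5–C10. The temporary C5 oxygen is removed via the enol triflate, and a (Z)-enol ether terminus delivers the C3 oxygen and its configuration in the same step.
4. The cyclohexanol comes from a ketone plus a (Z)-alkenylcerium reagent (C3, C4, C15). The ketone (C5–C10, C14) comes from a quinone monoketal by asymmetric conjugate alkenylation (C7 with C11–C13), 1,4-carbonyl transposition, alkoxide-directed vinylation (C1, C2 on C10), reduction (O8) and enolate hydroxylation (O6).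
5. Ring order: cyclohexane (from the arene) → ten-membered carbocycle (key step) → γ-lactone → epoxide.

Key step: step 16

Remark on descriptors: carbons carry the target numbering throughout; in the six-membered intermediates (ring C5–C10) β is the face of the C7 side chain and α the opposite face.
Assumption: (R)-BINAP is taken to deliver the alkenyl group to the required enone face in step 7 by analogy with 2-cyclohexenone; if the sense is opposite, the antipodal ligand is used.

**Route**

Step 1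
Reactants: 1 tert-butyldimethyl(prop-2-yn-1-yloxy)silane
Product: 2 2-[3-(tert-butyldimethylsilyloxy)prop-1-en-2-yl]-4,4,5,5-tetramethyl-1,3,2-dioxaborolane
Conditions: CuCl (cat.), 1,3-dimesitylimidazolinium chloride (cat.), NaOt-Bu (cat.), B2pin2, MeOH, THF, rt
Reagents that add atoms: bis(pinacolato)diboron, CC1(C)OB(OC1(C)C)B1OC(C)(C)C(C)(C)O1
Why: Carbene–copper-catalysed protoboration of a terminal propargylic ether should place boron on the internal carbon (α-selectivity with an N-aryl carbene ligand), and methanol protonates the alkenylcopper to give the 1,1-disubstituted alkenylboronate.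

Step 2
Reactants: 3 methyl propiolate; 4 4-methoxybenzyl alcohol
Product: 5 methyl (E)-3-[(4-methoxybenzyl)oxy]acrylate
Conditions: N-methylmorpholine (cat.), CH2Cl2, rt
Reagents that add atoms: none
Why: Amine-catalysed oxa-Michael addition of the alcohol to the ynoate should give the (E)-β-alkoxyacrylate.

Step 3
Reactants: 5 methyl (E)-3-[(4-methoxybenzyl)oxy]acrylate
Product: 7 methyl (Z)-2-iodo-3-[(4-methoxybenzyl)oxy]acrylate (iodine cis to the PMB-oxy group), via acetoxy iodide adduct 6 (not isolated)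
Conditions: N-iodosuccinimide, AcOH, CH2Cl2, rt; then Et3N, 0 °C → rt
Reagents that add atoms: N-iodosuccinimide, O=C1CCC(=O)N1I
Why: Iodoacetoxylation of the enol ether followed by base-induced loss of acetic acid (addition–elimination α-halogenation of a β-alkoxyacrylate) should give the α-iodide with iodine cis to the alkoxy group, as for the methoxy analogue.

Step 4
Reactants: 7 methyl (Z)-2-iodo-3-[(4-methoxybenzyl)oxy]acrylate
Product: 8 (Z)-2-iodo-3-[(4-methoxybenzyl)oxy]prop-2-en-1-ol
Conditions: i-Bu2AlH (2.2 equiv), CH2Cl2, −78 °C; aq. Rochelle salt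
Reagents that add atoms: none
Why: 1,2-Reduction of the ester with i-Bu2AlH at low temperature should leave the vinyl iodide and the enol ether geometry untouched.

Step 5
Reactants: 8 (Z)-2-iodo-3-[(4-methoxybenzyl)oxy]prop-2-en-1-ol
Product: 10 (Z)-2-iodo-1,3-bis[(4-methoxybenzyl)oxy]prop-1-ene, via sodium alkoxide 9 (not isolated)
Conditions: NaH, THF/DMF, 0 °C; then 4-methoxybenzyl chloride, n-Bu4NI (cat.), 0 °C → rt
Reagents that add atoms: 4-methoxybenzyl chloride, COc1ccc(CCl)cc1
Why: Williamson etherification of the primary allylic alkoxide.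

Step 6
Reactants: 11 4-methoxy-2-methylphenol
Product: 12 4,4-dimethoxy-2-methylcyclohexa-2,5-dien-1-one
Conditions: PhI(OAc)2, MeOH, 0 °C
Reagents that add atoms: methanol, CO
Why: Oxidative dearomatisation of a 4-methoxyphenol in methanol should give the quinone monoketal that already holds C5–C10 and C14.

Step 7
Reactants: 12 4,4-dimethoxy-2-methylcyclohexa-2,5-dien-1-one; 2 2-[3-(tert-butyldimethylsilyloxy)prop-1-en-2-yl]-4,4,5,5-tetramethyl-1,3,2-dioxaborolane
Product: 13 (R)-4,4-dimethoxy-2-methyl-5-[3-(tert-butyldimethylsilyloxy)prop-1-en-2-yl]cyclohex-2-en-1-one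
Conditions: [RhCl(cod)]2 (cat.), (R)-BINAP, aq. KOH, 1,4-dioxane, 40 °C
Reagents that add atoms: none
Why: Rhodium-catalysed asymmetric conjugate addition (Hayashi–Miyaura reaction) of the alkenylboronate should occur at the unsubstituted enone of the dienone, and the BINAP ligand sets the C7 stereocentre.

Step 8
Reactants: 13 (R)-4,4-dimethoxy-2-methyl-5-[3-(tert-butyldimethylsilyloxy)prop-1-en-2-yl]cyclohex-2-en-1-one
Product: 15 (4R,6R)-4-hydroxy-3-methyl-6-[3-(tert-butyldimethylsilyloxy)prop-1-en-2-yl]cyclohex-2-en-1-one, via allylic alcohol ketal 14 (not isolated)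
Conditions: NaBH4, CeCl3·7H2O, MeOH, −78 °C; then aq. oxalic acid, THF, 0 °C → rt
Reagents that add atoms: water, O
Why: Luche 1,2-reduction should deliver hydride trans to the C7 side chain (cis-carveol-type selectivity) to give the 5β-alcohol, and mild hydrolysis of the ketal then unveils the C8 enone (a formal 1,4-carbonyl transposition).

Step 9
Reactants: 15 (4R,6R)-4-hydroxy-3-methyl-6-[3-(tert-butyldimethylsilyloxy)prop-1-en-2-yl]cyclohex-2-en-1-one
Product: 17 (3R,4R,6R)-4-hydroxy-3-methyl-3-vinyl-6-[3-(tert-butyldimethylsilyloxy)prop-1-en-2-yl]cyclohexan-1-one (vinyl, OH and side chain all cis), via bromomagnesium alkoxide 16 (not isolated)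
Conditions: CH2=CHMgBr (4 equiv), THF, −78 → 0 °C; aq. NH4Cl
Reagents that add atoms: vinylmagnesium bromide, C=C[Mg]Br
Why: Alkoxide-directed (ligand-assisted) conjugate addition: the magnesium alkoxide on C5 should deliver the vinyl group to C10 of the β-methyl enone from its own face, so the quaternary centre forms with vinyl β (cis to O5 and to the C7 side chain) and methyl α.

Step 10
Reactants: 17 (3R,4R,6R)-4-hydroxy-3-methyl-3-vinyl-6-[3-(tert-butyldimethylsilyloxy)prop-1-en-2-yl]cyclohexan-1-one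
Product: 18 (2R,5R)-2-methyl-5-[3-(tert-butyldimethylsilyloxy)prop-1-en-2-yl]-2-vinylcyclohexane-1,4-dione
Conditions: Dess–Martin periodinane, NaHCO3, CH2Cl2, rt
Reagents that add atoms: none
Why: Dess–Martin oxidation of the secondary alcohol restores the C5 carbonyl without touching the alkenes or the silyl ether.

Step 11
Reactants: 18 (2R,5R)-2-methyl-5-[3-(tert-butyldimethylsilyloxy)prop-1-en-2-yl]-2-vinylcyclohexane-1,4-dione
Product: 19 (2R,4R,5R)-4-hydroxy-2-methyl-5-[3-(tert-butyldimethylsilyloxy)prop-1-en-2-yl]-2-vinylcyclohexan-1-one (8β-OH)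
Conditions: LiBH(s-Bu)3 (1.05 equiv), THF, −78 °C; aq. NH4Cl
Reagents that add atoms: none
Why: The bulky hydride should reduce only the C8 ketone (the C5 ketone is neopentylic) and attack from the equatorial side, because the axial C10 vinyl group blocks the other face, giving the axial 8β-alcohol cis to the C7 side chain.

Step 12
Reactants: 19 (2R,4R,5R)-4-hydroxy-2-methyl-5-[3-(tert-butyldimethylsilyloxy)prop-1-en-2-yl]-2-vinylcyclohexan-1-one
Product: 20 triethylsilyl ether of 19 (8β-OSiEt3)
Conditions: Et3SiOTf, 2,6-lutidine, CH2Cl2, −78 °C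
Reagents that add atoms: triethylsilyl trifluoromethanesulfonate, CC[Si](CC)(CC)OS(=O)(=O)C(F)(F)F
Why: Silylation of the hindered axial alcohol with the silyl triflate gives a group that can later be removed in the presence of tert-butyldimethylsilyl ethers.

Step 13
Reactants: 20 triethylsilyl ether of 19
Product: 22 6α-hydroxy ketone (2-methyl-2-vinylcyclohexanone with 6α-OH trans to the 7β side chain and 8β-OSiEt3), via potassium enolate 21 (not isolated)
Conditions: KN(SiMe3)2, THF, −78 °C; then 2-(phenylsulfonyl)-3-phenyloxaziridine, −78 °C; aq. NH4Cl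
Reagents that add atoms: 2-(phenylsulfonyl)-3-phenyloxaziridine, O=S(=O)(c1ccccc1)N1OC1c1ccccc1
Why: C6 is the only enolisable position, and oxaziridine oxidation of the enolate should occur anti to the C7 side chain and the axial 8β-silyloxy group, giving the 6α-alcohol.

Step 14
Reactants: 22 6α-hydroxy ketone
Product: 23 ketone with 6α-OSi(t-Bu)Me2, 7β-[3-(tert-butyldimethylsilyloxy)prop-1-en-2-yl], 8β-OSiEt3, 10α-methyl and 10β-vinyl (C5 carbonyl)
Conditions: t-BuMe2SiOTf, 2,6-lutidine, CH2Cl2, −78 → 0 °C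
Reagents that add atoms: tert-butyldimethylsilyl trifluoromethanesulfonate, CC(C)(C)[Si](C)(C)OS(=O)(=O)C(F)(F)F
Why: Silylation of the α-hydroxy ketone under non-basic conditions avoids α-ketol isomerisation.

Step 15
Reactants: 23 ketone (6α-OSi(t-Bu)Me2, 8β-OSiEt3, 10β-vinyl); 10 (Z)-2-iodo-1,3-bis[(4-methoxybenzyl)oxy]prop-1-ene
Product: 26 tertiary alcohol: the cyclohexanol of 23 bearing 5α-OH and a 5β-[(Z)-1,3-bis(4-methoxybenzyloxy)prop-1-en-2-yl] group (enol ether oxygen cis to C5; the two alkenyl groups on C5 and C10 cis), via alkenyllithium 24 (not isolated), via alkenylcerium dichloride 25 (not isolated)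
Conditions: 10, t-BuLi (2 equiv), Et2O, −78 °C; CeCl3, THF, −78 °C; then 23, −78 → −40 °C; pH 7 buffer
Reagents that add atoms: none
Why: Iodine–lithium exchange with retention gives an oxygen-chelated (Z)-β-alkoxyvinyllithium whose cerium derivative should add to the hindered, enolisable ketone by equatorial attack anti to the C6 silyloxy group (bulky nucleophile, Felkin–Anh polar effect), giving the axial 5α-alkoxide.

Step 16
Reactants: 26 tertiary alcohol
Product: 29 ten-membered enol triflate: (1(10)E,4E)-cyclodeca-1(10),4-diene with 5-OTf, 3-OPMB (3S), 4-CH2OPMB, 6-OSi(t-Bu)Me2, 7-[3-(tert-butyldimethylsilyloxy)prop-1-en-2-yl], 8-OSiEt3 and 10-methyl (C3 and C6 cis on C4=C5), via potassium alkoxide 27 (not isolated), via potassium enolate 28 (not isolated)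
Conditions: KN(SiMe3)2, 18-crown-6, THF, −78 → 0 °C; then PhNTf2, −78 → 0 °C
Reagents that add atoms: N-phenylbis(trifluoromethanesulfonimide), O=S(=O)(N(c1ccccc1)S(=O)(=O)C(F)(F)F)C(F)(F)F
Why: Deprotonation gives the potassium alkoxide of the 3-oxy-1,5-diene C2=C1–C10–C5(O–)–C4=C3, which should undergo an anionic oxy-Cope [3,3]-sigmatropic rearrangement in which C5–C10 breaks while C2–C3 forms, and the resulting enolate is trapped on oxygen by PhNTf2. The closest known reaction type is the anionic oxy-Cope ring expansion of 1,2-dialkenylcyclohexanols to cyclodec-5-enones with in situ enolate triflation. The ten-membered carbocycle is closed by a four-atom ring expansion of the cyclohexane through a six-membered chair transition state, not by an end-to-end cyclisation, so no high dilution is needed. In the accessible chair (C10 vinyl axial and C5 alkenyl equatorial on the cyclohexane chair that keeps the C6 and C7 substituents equatorial) C9 is pseudo-equatorial and C6 pseudo-axial, which gives the E C1=C10 bond and the ring-cis C4=C5 enolate. The new C3 stereocentre is controlled by the Z enol ether: its PMB-oxy group, cis to C5, is pseudo-axial on C3 and this translates into the 3S configuration. The step needs the cis-dialkenyl chair to win over the ring-flipped chair and the β-alkoxy enolate to survive until triflation; the first is secured by the ring substituents (the flipped chair would put the C5 alkenyl group and the C7 side chain both axial), the second by low temperature and immediate trapping.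

Step 17
Reactants: 29 ten-membered enol triflate
Product: 30 (1(10)E,4Z)-diene (C5–H; otherwise as 29)
Conditions: Pd(OAc)2 (cat.), PPh3, n-Bu3N, HCO2H, DMF, 60 °C
Reagents that add atoms: none
Why: Oxidative addition of zerovalent palladium into the enol triflate, formate decarboxylation to a palladium hydride and reductive elimination should replace OTf by H with retention of the double-bond geometry.

Step 18
Reactants: 30 (1(10)E,4Z)-diene
Product: 31 C8 alcohol (8-OH free; both tert-butyldimethylsilyl ethers and both PMB ethers kept)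
Conditions: PPTS (cat.), MeOH/CH2Cl2, 0 °C
Reagents that add atoms: none
Why: Mild acid-catalysed methanolysis should cleave the triethylsilyl ether selectively in the presence of the tert-butyldimethylsilyl ethers.

Step 19
Reactants: 31 C8 alcohol
Product: 32 C8 methacrylate
Conditions: methacrylic anhydride, Et3N, DMAP (cat.), CH2Cl2, 0 °C → rt
Reagents that add atoms: methacrylic anhydride, CC(=C)C(=O)OC(=O)C(C)=C
Why: DMAP-catalysed acylation of the secondary alcohol installs the ester with retention at C8.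

Step 20
Reactants: 32 C8 methacrylate
Product: 33 6,12-diol (6-OH and the primary allylic 12-OH free)
Conditions: HF·pyridine, pyridine, THF, 0 °C → rt
Reagents that add atoms: none
Why: Buffered fluoride cleavage removes both tert-butyldimethylsilyl ethers under slightly acidic conditions, which avoids migration of the methacrylate.

Step 21
Reactants: 33 6,12-diol
Product: 36 α-methylene γ-lactone (6,12-olide, trans-fused; 3-OPMB, 15-OPMB, 8-methacrylate, 1(10)E,4Z-diene), via hydroxy enal 34 (not isolated), via lactol 35 (not isolated)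
Conditions: TEMPO (cat.), PhI(OAc)2, CH2Cl2, rt
Reagents that add atoms: none
Why: Oxoammonium oxidation should take the primary allylic alcohol first; the enal closes with 6-OH to the lactol, which is oxidised on to the trans-fused α-methylene lactone.

Step 22
Reactants: 36 α-methylene γ-lactone
Product: 37 (1R,10R)-1,10-epoxide (bis-PMB ether of the target)
Conditions: D-fructose-derived Shi ketone (cat.), KHSO5 (as Oxone), K2CO3, n-Bu4NHSO4, MeCN/CH2(OMe)2, aq. Na2B4O7 buffer (pH 10.5), 0 °C
Reagents that add atoms: potassium peroxymonosulfate, [K+].[O-]S(=O)(=O)OO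
Why: Shi epoxidation should take only the electron-rich E-trisubstituted C1=C10 alkene (C4=C5 carries three allylic C–O bonds, the two enoates are electron-poor), and the chiral dioxirane selects the face that gives the (R,R)-type trans-epoxide, the two faces being offered by interconverting ring conformers.

Step 23
Reactants: 37 (1R,10R)-1,10-epoxide bis-PMB ether
Product: 38 target CNP0496616.1
Conditions: DDQ, CH2Cl2/pH 7 phosphate buffer, 0 °C → rt
Reagents that add atoms: none
Why: Oxidative cleavage of the two allylic PMB ethers under buffered conditions should leave the epoxide, the esters and the alkenes intact.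

**Compound list**

1 | tert-butyldimethyl(prop-2-yn-1-yloxy)silane | C#CCO[Si](C)(C)C(C)(C)C | starting material
2 | 2-[3-(tert-butyldimethylsilyloxy)prop-1-en-2-yl]-4,4,5,5-tetramethyl-1,3,2-dioxaborolane | C=C(CO[Si](C)(C)C(C)(C)C)B1OC(C)(C)C(C)(C)O1 | intermediate
3 | methyl propiolate | C#CC(=O)OC | starting material
4 | 4-methoxybenzyl alcohol | COc1ccc(CO)cc1 | starting material
5 | methyl (E)-3-[(4-methoxybenzyl)oxy]acrylate | COC(=O)/C=C/OCc1ccc(OC)cc1 | intermediate
6 | methyl 3-acetoxy-2-iodo-3-[(4-methoxybenzyl)oxy]propanoate (diastereomer mixture) | COC(=O)C(I)C(OC(C)=O)OCc1ccc(OC)cc1 | intermediate (not isolated)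
7 | methyl (Z)-2-iodo-3-[(4-methoxybenzyl)oxy]acrylate | COC(=O)/C(I)=C/OCc1ccc(OC)cc1 | intermediate
8 | (Z)-2-iodo-3-[(4-methoxybenzyl)oxy]prop-2-en-1-ol | OC/C(I)=C/OCc1ccc(OC)cc1 | intermediate
9 | sodium alkoxide of 8 | [Na]OC/C(I)=C/OCc1ccc(OC)cc1 | intermediate (not isolated)
10 | (Z)-2-iodo-1,3-bis[(4-methoxybenzyl)oxy]prop-1-ene | COc1ccc(COC/C(I)=C/OCc2ccc(OC)cc2)cc1 | intermediate
11 | 4-methoxy-2-methylphenol | Cc1cc(OC)ccc1O | starting material
12 | 4,4-dimethoxy-2-methylcyclohexa-2,5-dien-1-one | COC1(OC)C=CC(=O)C(C)=C1 | intermediate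
13 | (R)-4,4-dimethoxy-2-methyl-5-[3-(tert-butyldimethylsilyloxy)prop-1-en-2-yl]cyclohex-2-en-1-one | O=C1C(C)=CC(OC)(OC)[C@@H](C(=C)CO[Si](C)(C)C(C)(C)C)C1 | intermediate
14 | (1R,5R)-4,4-dimethoxy-2-methyl-5-[3-(tert-butyldimethylsilyloxy)prop-1-en-2-yl]cyclohex-2-en-1-ol | O[C@H]1C(C)=CC(OC)(OC)[C@@H](C(=C)CO[Si](C)(C)C(C)(C)C)C1 | intermediate (not isolated)
15 | (4R,6R)-4-hydroxy-3-methyl-6-[3-(tert-butyldimethylsilyloxy)prop-1-en-2-yl]cyclohex-2-en-1-one | O=C1C=C(C)[C@H](O)C[C@@H]1C(=C)CO[Si](C)(C)C(C)(C)C | intermediate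
16 | bromomagnesium alkoxide of 15 | O=C1C=C(C)[C@H](O[Mg]Br)C[C@@H]1C(=C)CO[Si](C)(C)C(C)(C)C | intermediate (not isolated)
17 | (3R,4R,6R)-4-hydroxy-3-methyl-3-vinyl-6-[3-(tert-butyldimethylsilyloxy)prop-1-en-2-yl]cyclohexan-1-one | O=C1C[C@](C)(C=C)[C@H](O)C[C@@H]1C(=C)CO[Si](C)(C)C(C)(C)C | intermediate
18 | (2R,5R)-2-methyl-5-[3-(tert-butyldimethylsilyloxy)prop-1-en-2-yl]-2-vinylcyclohexane-1,4-dione | O=C1C[C@](C)(C=C)C(=O)C[C@@H]1C(=C)CO[Si](C)(C)C(C)(C)C | intermediate
19 | (2R,4R,5R)-4-hydroxy-2-methyl-5-[3-(tert-butyldimethylsilyloxy)prop-1-en-2-yl]-2-vinylcyclohexan-1-one | O[C@@H]1C[C@](C)(C=C)C(=O)C[C@@H]1C(=C)CO[Si](C)(C)C(C)(C)C | intermediate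
20 | triethylsilyl ether of 19 (8β-OSiEt3) | CC[Si](CC)(CC)O[C@@H]1C[C@](C)(C=C)C(=O)C[C@@H]1C(=C)CO[Si](C)(C)C(C)(C)C | intermediate
21 | potassium enolate of 20 (C5=C6) | CC[Si](CC)(CC)O[C@@H]1C[C@](C)(C=C)C(O[K])=C[C@@H]1C(=C)CO[Si](C)(C)C(C)(C)C | intermediate (not isolated)
22 | 6α-hydroxy ketone (6α-OH trans to the 7β side chain, 8β-OSiEt3, 10β-vinyl) | CC[Si](CC)(CC)O[C@@H]1C[C@](C)(C=C)C(=O)[C@@H](O)[C@@H]1C(=C)CO[Si](C)(C)C(C)(C)C | intermediate
23 | ketone with 6α-OSi(t-Bu)Me2, 7β side chain, 8β-OSiEt3, 10α-methyl, 10β-vinyl | CC[Si](CC)(CC)O[C@@H]1C[C@](C)(C=C)C(=O)[C@@H](O[Si](C)(C)C(C)(C)C)[C@@H]1C(=C)CO[Si](C)(C)C(C)(C)C | intermediate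
24 | (E)-1,3-bis(4-methoxybenzyloxy)prop-1-en-2-yllithium (Li cis to the enol oxygen) | COc1ccc(COC/C([Li])=C/OCc2ccc(OC)cc2)cc1 | intermediate (not isolated)
25 | (Z)-1,3-bis(4-methoxybenzyloxy)prop-1-en-2-ylcerium dichloride | COc1ccc(COC/C([Ce](Cl)Cl)=C/OCc2ccc(OC)cc2)cc1 | intermediate (not isolated)
26 | tertiary alcohol: 5α-OH, 5β-[(Z)-1,3-bis(4-methoxybenzyloxy)prop-1-en-2-yl] adduct of 23 | CC[Si](CC)(CC)O[C@@H]1C[C@](C)(C=C)[C@](O)(/C(COCc2ccc(OC)cc2)=C\OCc2ccc(OC)cc2)[C@@H](O[Si](C)(C)C(C)(C)C)[C@@H]1C(=C)CO[Si](C)(C)C(C)(C)C | intermediate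
27 | potassium alkoxide of 26 | CC[Si](CC)(CC)O[C@@H]1C[C@](C)(C=C)[C@](O[K])(/C(COCc2ccc(OC)cc2)=C\OCc2ccc(OC)cc2)[C@@H](O[Si](C)(C)C(C)(C)C)[C@@H]1C(=C)CO[Si](C)(C)C(C)(C)C | intermediate (not isolated)
28 | ten-membered potassium enolate (C4=C5–OK, C3 and C6 cis; 1(10)E; 3S) | CC[Si](CC)(CC)O[C@@H]1C/C(C)=C/C[C@H](OCc2ccc(OC)cc2)/C(COCc2ccc(OC)cc2)=C(O[K])\[C@@H](O[Si](C)(C)C(C)(C)C)[C@@H]1C(=C)CO[Si](C)(C)C(C)(C)C | intermediate (not isolated)
29 | ten-membered enol triflate (5-OTf; 1(10)E,4E; 3S) | CC[Si](CC)(CC)O[C@@H]1C/C(C)=C/C[C@H](OCc2ccc(OC)cc2)/C(COCc2ccc(OC)cc2)=C(OS(=O)(=O)C(F)(F)F)\[C@@H](O[Si](C)(C)C(C)(C)C)[C@@H]1C(=C)CO[Si](C)(C)C(C)(C)C | intermediate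
30 | (1(10)E,4Z)-diene with 3-OPMB, 15-OPMB, 6-OSi(t-Bu)Me2, 12-OSi(t-Bu)Me2, 8-OSiEt3 | CC[Si](CC)(CC)O[C@@H]1C/C(C)=C/C[C@H](OCc2ccc(OC)cc2)/C(COCc2ccc(OC)cc2)=C\[C@@H](O[Si](C)(C)C(C)(C)C)[C@@H]1C(=C)CO[Si](C)(C)C(C)(C)C | intermediate
31 | C8 alcohol of 30 | O[C@@H]1C/C(C)=C/C[C@H](OCc2ccc(OC)cc2)/C(COCc2ccc(OC)cc2)=C\[C@@H](O[Si](C)(C)C(C)(C)C)[C@@H]1C(=C)CO[Si](C)(C)C(C)(C)C | intermediate
32 | C8 methacrylate | C=C(C)C(=O)O[C@@H]1C/C(C)=C/C[C@H](OCc2ccc(OC)cc2)/C(COCc2ccc(OC)cc2)=C\[C@@H](O[Si](C)(C)C(C)(C)C)[C@@H]1C(=C)CO[Si](C)(C)C(C)(C)C | intermediate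
33 | 6,12-diol | C=C(C)C(=O)O[C@@H]1C/C(C)=C/C[C@H](OCc2ccc(OC)cc2)/C(COCc2ccc(OC)cc2)=C\[C@@H](O)[C@@H]1C(=C)CO | intermediate
34 | hydroxy enal (C12 aldehyde, 6-OH) | C=C(C)C(=O)O[C@@H]1C/C(C)=C/C[C@H](OCc2ccc(OC)cc2)/C(COCc2ccc(OC)cc2)=C\[C@@H](O)[C@@H]1C(=C)C=O | intermediate (not isolated)
35 | lactol (C12 hemiacetal, either epimer) | C=C(C)C(=O)O[C@@H]1C/C(C)=C/C[C@H](OCc3ccc(OC)cc3)/C(COCc3ccc(OC)cc3)=C\[C@H]2OC(O)C(=C)[C@@H]21 | intermediate (not isolated)
36 | α-methylene γ-lactone (6,12-olide; 1(10)E,4Z-diene; 3,15-bis-PMB ether; 8-methacrylate) | C=C(C)C(=O)O[C@@H]1C/C(C)=C/C[C@H](OCc3ccc(OC)cc3)/C(COCc3ccc(OC)cc3)=C\[C@H]2OC(=O)C(=C)[C@@H]21 | intermediate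
37 | (1R,10R)-1,10-epoxide, 3,15-bis-PMB ether of the target | C=C(C)C(=O)O[C@@H]1C[C@@]2(C)O[C@@H]2C[C@H](OCc3ccc(OC)cc3)/C(COCc3ccc(OC)cc3)=C\[C@H]2OC(=O)C(=C)[C@@H]21 | intermediate
38 | CNP0496616.1 | C=C(C)C(=O)O[C@@H]1C[C@@]2(C)O[C@@H]2C[C@H](O)/C(CO)=C\[C@H]2OC(=O)C(=C)[C@@H]21 | target

**Totals and risks**

Total step count: 23. Longest linear sequence: 18 steps (steps 6–23, from 11).

Steps most likely to fail:

Step 16. The potassium enolate formed by the rearrangement carries two β-alkoxy groups (O3 and O15) and may lose an alkoxide by β-elimination before it is triflated. The rearrangement may also be too slow at temperatures where the enolate survives, because the Z enol ether puts its oxygen pseudo-axial. The fallback is the neutral variant, in which no free enolate is present during the ring expansion. It sets out from 26: silylation (Me3SiOTf, 2,6-lutidine) gives the trimethylsilyl ether F1. Thermal siloxy-Cope rearrangement (toluene, sealed base-washed tube, about 180 °C) through the same chair should give the ten-membered trimethylsilyl enol ether F2. Cleavage with MeLi at −78 °C gives the lithium enolate F3, which is less prone to elimination and is triflated at once with PhNTf2. This returns to the route at 29.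

Step 15. The alkenyllithium may decompose by β-elimination of its allylic alkoxide, or it may enolise the very hindered ketone at C6 instead of adding. The fallback uses a less basic nucleophile without an allylic leaving group and sets out from 7 and 23. Iodine–magnesium exchange of 7 (i-PrMgCl·LiCl, THF, −40 °C) gives the ester-stabilised alkenylmagnesium chloride F4. This is added to 23 in the presence of LaCl3·2LiCl to give the hydroxy ester F5. Reduction with i-Bu2AlH gives the diol F6. Selective etherification of the primary allylic hydroxyl (NaH, 4-methoxybenzyl chloride) comes back to the route at 26.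

Step 9. Direct 1,2-addition to the C8 carbonyl, or enolisation, may outrun the directed delivery of vinyl to the fully substituted β-carbon.

**Further compounds**

F1 | step 16 | trimethylsilyl ether of 26 | CC[Si](CC)(CC)O[C@@H]1C[C@](C)(C=C)[C@](O[Si](C)(C)C)(/C(COCc2ccc(OC)cc2)=C\OCc2ccc(OC)cc2)[C@@H](O[Si](C)(C)C(C)(C)C)[C@@H]1C(=C)CO[Si](C)(C)C(C)(C)C
F2 | step 16 | ten-membered trimethylsilyl enol ether | CC[Si](CC)(CC)O[C@@H]1C/C(C)=C/C[C@H](OCc2ccc(OC)cc2)/C(COCc2ccc(OC)cc2)=C(O[Si](C)(C)C)\[C@@H](O[Si](C)(C)C(C)(C)C)[C@@H]1C(=C)CO[Si](C)(C)C(C)(C)C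
F3 | step 16 | ten-membered lithium enolate | CC[Si](CC)(CC)O[C@@H]1C/C(C)=C/C[C@H](OCc2ccc(OC)cc2)/C(COCc2ccc(OC)cc2)=C(O[Li])\[C@@H](O[Si](C)(C)C(C)(C)C)[C@@H]1C(=C)CO[Si](C)(C)C(C)(C)C
F4 | step 15 | (Z)-1-methoxycarbonyl-2-(4-methoxybenzyloxy)vinylmagnesium chloride | COC(=O)/C([Mg]Cl)=C/OCc1ccc(OC)cc1
F5 | step 15 | hydroxy ester adduct of 23 | CC[Si](CC)(CC)O[C@@H]1C[C@](C)(C=C)[C@](O)(/C(C(=O)OC)=C\OCc2ccc(OC)cc2)[C@@H](O[Si](C)(C)C(C)(C)C)[C@@H]1C(=C)CO[Si](C)(C)C(C)(C)C
F6 | step 15 | diol (C15 hydroxymethyl, tertiary C5 alcohol) | CC[Si](CC)(CC)O[C@@H]1C[C@](C)(C=C)[C@](O)(/C(CO)=C\OCc2ccc(OC)cc2)[C@@H](O[Si](C)(C)C(C)(C)C)[C@@H]1C(=C)CO[Si](C)(C)C(C)(C)C
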